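**Plan**

- Ring A is the phenol ring (OH on C1, bromines on C2–C4, aryloxy on C6); ring B is the 2,4-dibromophenyl ring (primed numbers).
- The retrosynthesis first removes the two ring-A bromines ortho and para to the hydroxyl (C2–Br, C4–Br), then the O–CH3 bond of a methyl-protected phenol.
- It then cuts ring B at C1′–C2′ and C5′–C6′. Ring B has Br on C2′ and C4′ and H on C3′ and C5′, which is the C3–C6 pattern of 3,5-dibromo-2-pyrone; C1′(O)–C6′(H) is an aryloxyacetylene unit.
- Forward: coumalic acid gives the dibromopyrone; 4-bromoguaiacol, which already carries the C3 bromine para to the future ether oxygen, gives the aryl ethynyl ether through its dichlorovinyl ether.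
- A [4+2] cycloaddition with CO2 extrusion then builds ring B on the ether oxygen; demethylation and dibromination finish ring A.
- No stereochemistry has to be set at any stage.

Key step: step 4

Remark: the target has no stereocentre and the diaryl ether axis rotates freely, so it is achiral and "single enantiomer" reduces to the constitution shown.

**Route**

Step 1
Reactants: 1 coumalic acid (2-oxo-2H-pyran-5-carboxylic acid)
Product: 2 3,5-dibromo-2H-pyran-2-one
Conditions: NBS (2.5 equiv), LiOAc, MeCN–H2O 9:1, rt
Reagents that add atoms: N-bromosuccinimide, O=C1CCC(=O)N1Br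
Why: One-pot halodecarboxylation (Hunsdiecker-type ipso-bromination of the carboxyl-bearing C5 with loss of CO2) together with electrophilic bromination at C3, the two nucleophilic carbons of the pyrone dienol-ether system, is an established way from coumalic acid to this dibromopyrone.

Step 2
Reactants: 3 4-bromo-2-methoxyphenol; 4 trichloroethylene
Product: 6 (E)-4-bromo-1-[(1,2-dichloroethenyl)oxy]-2-methoxybenzene, via dichloroacetylene 5 (not isolated)
Conditions: K2CO3, DMF, 70 °C
Reagents that add atoms: none
Why: The base turns trichloroethylene into dichloroacetylene, and anti addition of the phenoxide across this haloalkyne (nucleophilic addition, then protonation) should give the E-1,2-dichlorovinyl ether without touching the aryl bromide.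

Step 3
Reactants: 6 (E)-4-bromo-1-[(1,2-dichloroethenyl)oxy]-2-methoxybenzene
Product: 9 4-bromo-1-(ethynyloxy)-2-methoxybenzene, via chloroalkynyl ether 7 (not isolated), via lithium acetylide 8 (not isolated)
Conditions: n-BuLi (2.05 equiv, slow addition), Et2O, −78 °C; then H2O, −78 °C → 0 °C; product kept cold in solution and used at once
Reagents that add atoms: none
Why: Greene-type alkynyl ether synthesis, in which the first equivalent of n-BuLi dehydrochlorinates to the chloroalkyne, the second exchanges chlorine for lithium at the sp carbon and water protonates the acetylide; both events should outrun bromine–lithium exchange on the electron-rich aryl bromide in ether at −78 °C when the base is added slowly and not in excess.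

Step 4
Reactants: 9 4-bromo-1-(ethynyloxy)-2-methoxybenzene; 2 3,5-dibromo-2H-pyran-2-one
Product: 11 4-bromo-1-(2,4-dibromophenoxy)-2-methoxybenzene, via bridged lactone 10 (not isolated)
Conditions: 2 (1.5 equiv), BHT (cat.), toluene, sealed tube, 110 °C, 9 added slowly
Reagents that add atoms: none
Why: Proposed new method: the electron-poor diene C3=C4–C5=C6 of pyrone 2 and the oxygen-polarised alkyne of 9 should combine in an inverse-electron-demand [4+2] cycloaddition to the 2-oxabicyclo[2.2.2]octadienone 10, which loses CO2 by retro-[4+2] at the reaction temperature and so gives the arene directly, with no oxidation step. The closest known reactions are the Diels–Alder/CO2-extrusion benzannulation of 2-pyrones with alkynes, including heteroatom-substituted ones, and the inverse-demand cycloadditions of 3,5-dibromo-2-pyrone with enol ethers; an aryl ethynyl ether as the 2π partner is the untested element. Ring B is closed by an intermolecular [4+2] that forms C1′–C2′ (oxygen-bearing alkyne carbon to pyrone C3) and C5′–C6′ (pyrone C6 to the terminal CH), and the new six-membered carbocycle becomes aromatic when the lactone bridge leaves. No stereocentre results, because the two bridgehead centres of 10 vanish on aromatisation. The step needs one regiochemistry, and polarisation should secure it: the nucleophilic terminal carbon of the ynol ether bonds to C6, the pyrone carbon with the largest LUMO coefficient, as enol ethers do with 3-bromo- and 3,5-dibromo-2-pyrone, so the ether oxygen ends up ortho and para to the two bromines. The aryl ynol ether has no O-alkyl β-hydrogen and therefore cannot fragment to a ketene by retro-ene reaction on heating.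

Step 5
Reactants: 11 4-bromo-1-(2,4-dibromophenoxy)-2-methoxybenzene
Product: 13 5-bromo-2-(2,4-dibromophenoxy)phenol, via aryloxydibromoborane 12 (not isolated)
Conditions: BBr3 (1.5 equiv), CH2Cl2, −78 °C → rt; then H2O
Reagents that add atoms: none
Why: Lewis-acid ether cleavage, in which BBr3 coordinates the methoxy oxygen and bromide removes the methyl group by SN2, while the diaryl ether (no sp3 carbon to attack) and the aryl bromides stay inert.

Step 6
Reactants: 13 5-bromo-2-(2,4-dibromophenoxy)phenol
Product: 15 2,3,4-tribromo-6-(2,4-dibromophenoxy)phenol, via para-brominated phenol 14 (not isolated)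
Conditions: Br2 (2.05 equiv), AcOH–CH2Cl2, 0 °C → rt
Reagents that add atoms: bromine, BrBr
Why: Electrophilic aromatic bromination under control of the free hydroxyl, whose para and remaining ortho positions are the only strongly activated sites (the other ortho position carries the aryloxy group and ring B is deactivated by two bromines), so two equivalents of bromine should stop at the tribrominated ring A.

**Compound list**

1 | coumalic acid (2-oxo-2H-pyran-5-carboxylic acid) | O=C(O)C1=COC(=O)C=C1 | starting material
2 | 3,5-dibromo-2H-pyran-2-one | O=C1OC=C(Br)C=C1Br | intermediate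
3 | 4-bromo-2-methoxyphenol | COc1cc(Br)ccc1O | starting material
4 | trichloroethylene | ClC=C(Cl)Cl | starting material
5 | dichloroacetylene (not isolated) | ClC#CCl | intermediate
6 | (E)-4-bromo-1-[(1,2-dichloroethenyl)oxy]-2-methoxybenzene | COc1cc(Br)ccc1O/C(Cl)=C\Cl | intermediate
7 | 4-bromo-1-[(chloroethynyl)oxy]-2-methoxybenzene (not isolated) | COc1cc(Br)ccc1OC#CCl | intermediate
8 | [(4-bromo-2-methoxyphenoxy)ethynyl]lithium (not isolated) | COc1cc(Br)ccc1OC#C[Li] | intermediate
9 | 4-bromo-1-(ethynyloxy)-2-methoxybenzene | COc1cc(Br)ccc1OC#C | intermediate
10 | 4,7-dibromo-5-(4-bromo-2-methoxyphenoxy)-2-oxabicyclo[2.2.2]octa-5,7-dien-3-one (racemic, bridgehead configuration fixed by the bicycle; not isolated) | COc1cc(Br)ccc1OC1=CC2OC(=O)C1(Br)C=C2Br | intermediate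
11 | 4-bromo-1-(2,4-dibromophenoxy)-2-methoxybenzene | COc1cc(Br)ccc1Oc1ccc(Br)cc1Br | intermediate
12 | dibromo[5-bromo-2-(2,4-dibromophenoxy)phenoxy]borane (not isolated) | BrB(Br)Oc1cc(Br)ccc1Oc1ccc(Br)cc1Br | intermediate
13 | 5-bromo-2-(2,4-dibromophenoxy)phenol | Oc1cc(Br)ccc1Oc1ccc(Br)cc1Br | intermediate
14 | 4,5-dibromo-2-(2,4-dibromophenoxy)phenol (not isolated) | Oc1cc(Br)c(Br)cc1Oc1ccc(Br)cc1Br | intermediate
15 | 2,3,4-tribromo-6-(2,4-dibromophenoxy)phenol | Oc1c(Oc2ccc(Br)cc2Br)cc(Br)c(Br)c1Br | target

**Count**

Total steps: 6. Longest linear sequence: 5 steps (steps 2–6, from 4-bromo-2-methoxyphenol); the pyrone branch (step 1) joins at step 4.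

**Steps most likely to fail**

1. Step 4. The cycloaddition may be slower than thermal oligomerisation of the terminal ynol ether, or the regiochemical preference may leak towards the 3,5-dibromophenyl ether. The fallback builds the same diaryl ether by classical aromatic substitution; it sets out from 3 and comes back at 11. Phenol 3 is joined to commercial 4-bromo-1-fluoro-2-nitrobenzene by nucleophilic aromatic substitution (K2CO3, DMF, 80 °C) to give 4-bromo-1-(4-bromo-2-nitrophenoxy)-2-methoxybenzene F1. Reduction of the nitro group with iron and ammonium chloride in aqueous ethanol should give 5-bromo-2-(4-bromo-2-methoxyphenoxy)aniline F2. Diazotisation (NaNO2, aqueous HBr, 0 °C) to 5-bromo-2-(4-bromo-2-methoxyphenoxy)benzenediazonium bromide F3, followed by a Sandmeyer reaction with CuBr, puts the ortho bromine in place and delivers 11.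

2. Step 3. Bromine–lithium exchange on ring A may compete with the elimination and exchange sequence, which would strip the ring-A bromine, and the terminal ynol ether may decompose during isolation. The fallback makes the alkyne without an organolithium; it sets out from 3 and comes back at 9. Copper(II)-mediated O-vinylation of 3 with the 2,4,6-trivinylcyclotriboroxane–pyridine complex (Cu(OAc)2, pyridine, CH2Cl2, rt, air) gives 4-bromo-1-(ethenyloxy)-2-methoxybenzene F4. Addition of bromine to the enol ether double bond (Br2, CH2Cl2, −78 °C) gives racemic 4-bromo-1-(1,2-dibromoethoxy)-2-methoxybenzene F5. Twofold dehydrobromination with KHMDS (2.2 equiv, THF, −78 °C), a hindered amide base that does not exchange with aryl bromides, should pass through (Z)-4-bromo-1-[(2-bromoethenyl)oxy]-2-methoxybenzene F6 and end at 9.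

3. Step 6. Site control may be lost once the second bromine has to enter: bromination could spill onto ring B or the position next to the aryloxy group, or stall after the first substitution. The fallback delivers the two bromines in separate operations under different directing groups; it sets out from 11 and comes back at 15. Bromination of 11 para to the methoxy group (NBS, MeCN, rt) gives 1,2-dibromo-4-(2,4-dibromophenoxy)-5-methoxybenzene F7. Cleavage of the methyl ether with BBr3 then gives 14 as an isolated compound. A single amine-catalysed ortho-bromination of the phenol (NBS 1.0 equiv, cat. i-Pr2NH, CH2Cl2, 0 °C) completes 15.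

**Further compounds**

F1 | step 4 | 4-bromo-1-(4-bromo-2-nitrophenoxy)-2-methoxybenzene | COc1cc(Br)ccc1Oc1ccc(Br)cc1[N+](=O)[O-]
F2 | step 4 | 5-bromo-2-(4-bromo-2-methoxyphenoxy)aniline | COc1cc(Br)ccc1Oc1ccc(Br)cc1N
F3 | step 4 | 5-bromo-2-(4-bromo-2-methoxyphenoxy)benzenediazonium bromide | COc1cc(Br)ccc1Oc1ccc(Br)cc1[N+]#N.[Br-]
F4 | step 3 | 4-bromo-1-(ethenyloxy)-2-methoxybenzene | COc1cc(Br)ccc1OC=C
F5 | step 3 | 4-bromo-1-(1,2-dibromoethoxy)-2-methoxybenzene (racemic) | COc1cc(Br)ccc1OC(Br)CBr
F6 | step 3 | (Z)-4-bromo-1-[(2-bromoethenyl)oxy]-2-methoxybenzene | COc1cc(Br)ccc1O/C=C\Br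
F7 | step 6 | 1,2-dibromo-4-(2,4-dibromophenoxy)-5-methoxybenzene | COc1cc(Br)c(Br)cc1Oc1ccc(Br)cc1Br
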